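**Retrosynthetic overview**

- The target is 3,4,7-tribromo-2-chloro-1H-indole. Its benzo ring carries hydrogen only at C5–C6, a two-carbon unit that maps onto acetylene, and the flanking carbons C4 and C7 carry bromine, which maps onto silicon on two alkyne termini.
- Late disconnections: C3–Br (NBS on the NH-indole), N–Ts, C2–Cl (C2 lithiation of the N-tosylindole), the C2=C3 double bond (indoline dehydrogenation), then both C–Br bonds back to C–SiMe3 (ipso-bromodesilylation).
- Key disconnection: Rh-catalysed [2+2+2] of the bis-silyl ynamide diyne 7 with acetylene 8, forming C3a–C7a, C4–C5 and C6–C7. The five-membered nitrogen ring closes at the metallacycle stage and the benzene ring directly after it, in one operation.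
- Diyne 7 is assembled from 4-(trimethylsilyl)but-3-yn-1-ol, tert-butyl tosylcarbamate (Mitsunobu, Boc removal) and a silylethynyl iodonium salt (N-alkynylation).

Key step: step 4

Remark: the target is a planar, achiral indole with no stereocentre, so no stereocontrol is required; iodonium salt 5 is taken as a commercial reagent.

**Step 1**
Reactants: 1 4-(trimethylsilyl)but-3-yn-1-ol; 2 tert-butyl tosylcarbamate
Product: 3 tert-butyl tosyl[4-(trimethylsilyl)but-3-yn-1-yl]carbamate
Conditions: PPh3, DIAD, THF, 0 °C to rt
Reagents that add atoms: none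
Why: Mitsunobu reaction, in which the acidic N–H of the Boc-sulfonamide is alkylated by the primary alcohol activated as its alkoxyphosphonium salt, while the alkynylsilane is inert.

**Step 2**
Reactants: 3 tert-butyl tosyl[4-(trimethylsilyl)but-3-yn-1-yl]carbamate
Product: 4 4-methyl-N-[4-(trimethylsilyl)but-3-yn-1-yl]benzenesulfonamide
Conditions: TFA, CH2Cl2, rt
Reagents that add atoms: none
Why: Acidolytic Boc cleavage (loss of the tert-butyl cation, then decarboxylation), which the alkynylsilane and the sulfonamide should tolerate at room temperature.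

**Step 3**
Reactants: 4 4-methyl-N-[4-(trimethylsilyl)but-3-yn-1-yl]benzenesulfonamide; 5 phenyl[(trimethylsilyl)ethynyl]iodonium trifluoromethanesulfonate
Product: 7 4-methyl-N-[(trimethylsilyl)ethynyl]-N-[4-(trimethylsilyl)but-3-yn-1-yl]benzenesulfonamide, via potassium N-[4-(trimethylsilyl)but-3-yn-1-yl]tosylamide 6 (not isolated)
Conditions: KHMDS, PhMe, 0 °C; then 5, 0 °C to rt
Reagents that add atoms: none
Why: N-alkynylation of a sulfonamide anion with an alkynyliodonium salt, in which conjugate addition to the β-carbon, loss of iodobenzene to an alkylidene carbene and a 1,2-silyl shift should deliver the N-(silylethynyl) ynamide, the established entry to N-tosyl silyl-ynamides.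

**Step 4**
Reactants: 7 4-methyl-N-[(trimethylsilyl)ethynyl]-N-[4-(trimethylsilyl)but-3-yn-1-yl]benzenesulfonamide; 8 acetylene
Product: 9 1-tosyl-4,7-bis(trimethylsilyl)indoline
Conditions: RhCl(PPh3)3 (10 mol%), HC≡CH (1 atm), PhMe, 60 °C, slow addition of 7
Reagents that add atoms: none
Why: Rh(I) should bind both alkynes of 7 and couple them oxidatively through their inner carbons to a bicyclic rhodacyclopentadiene that carries both silyl groups alpha to the metal; acetylene then inserts into a Rh–C bond and C–C reductive elimination releases the arene and returns Rh(I). The closest known reaction is the Rh(I)-catalysed crossed [2+2+2] cyclotrimerization of N-sulfonyl ynamide 1,6-diynes with acetylene to indolines, run here on a diyne capped by silicon at both ends. The five-membered nitrogen ring closes by the intramolecular oxidative coupling (C3a–C7a, ring size fixed by the N–CH2–CH2 tether), and the benzene ring closes by intermolecular insertion of acetylene followed by reductive elimination (C4–C5 and C6–C7). No stereocentre is formed. The step needs cross-selectivity over self-reaction of the diyne and over consumption of the catalyst by acetylene alone: the two trimethylsilyl caps keep a second diyne from inserting, a standing excess of the small alkyne with slow addition of 7 supplies the metallacycle with acetylene only, and regiochemistry cannot vary because the tether fixes C3a–C7a and acetylene is symmetric, so silicon must end on C4 and C7.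

**Step 5**
Reactants: 9 1-tosyl-4,7-bis(trimethylsilyl)indoline
Product: 11 4,7-dibromo-1-tosylindoline, via 7-bromo-1-tosyl-4-(trimethylsilyl)indoline 10 (not isolated)
Conditions: Br2 (2.2 equiv), CH2Cl2, 0 °C to rt, dark; aq Na2S2O3
Reagents that add atoms: bromine, BrBr
Why: Electrophilic ipso-bromodesilylation, in which attack at each silicon-bearing carbon gives a Wheland cation stabilised by the β-C–Si bond and loss of Me3SiBr restores the arene; the crowded C7 silyl group ortho to nitrogen should react first, and ipso attack at C4 should outrun bromination of C5–H para to the weakly donating sulfonamide nitrogen.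

**Step 6**
Reactants: 11 4,7-dibromo-1-tosylindoline
Product: 12 4,7-dibromo-1-tosyl-1H-indole
Conditions: DDQ (3 equiv), PhCl, 130 °C
Reagents that add atoms: none
Why: DDQ dehydrogenation of an N-sulfonylindoline (hydride abstraction from the C2–C3 unit, then proton loss), driven by aromatisation to the indole; the deactivated substrate is given excess oxidant and heat.

**Step 7**
Reactants: 12 4,7-dibromo-1-tosyl-1H-indole
Product: 14 4,7-dibromo-2-chloro-1-tosyl-1H-indole, via 4,7-dibromo-2-lithio-1-tosyl-1H-indole 13 (not isolated)
Conditions: LDA (1.2 equiv), THF, −78 °C; then C2Cl6, −78 °C to rt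
Reagents that add atoms: hexachloroethane, ClC(Cl)(Cl)C(Cl)(Cl)Cl
Why: Directed C2 lithiation of an N-sulfonylindole (the sulfonyl group acidifies and coordinates at C2, and the amide base does not undergo bromine–lithium exchange) followed by chlorine transfer from hexachloroethane, the standard route to 2-chloro-N-sulfonylindoles.

**Step 8**
Reactants: 14 4,7-dibromo-2-chloro-1-tosyl-1H-indole
Product: 15 4,7-dibromo-2-chloro-1H-indole
Conditions: KOH, THF/MeOH/H2O, rt; aq NH4Cl
Reagents that add atoms: none
Why: Nucleophilic N-desulfonylation of an N-sulfonylindole by attack of hydroxide at sulfur, helped by the good trihaloindolide leaving group and by relief of strain between the tosyl group and its C7–Br and C2–Cl neighbours; the NH 2-chloroindole should be kept away from acid and used at once.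

**Step 9**
Reactants: 15 4,7-dibromo-2-chloro-1H-indole
Product: 16 3,4,7-tribromo-2-chloro-1H-indole
Conditions: NBS (1.0 equiv), DMF, 0 °C
Reagents that add atoms: N-bromosuccinimide, O=C1CCC(=O)N1Br
Why: Electrophilic aromatic substitution of an NH-indole by NBS at C3, the only free position of the pyrrole ring and its most nucleophilic carbon, while the benzo ring is deactivated by two bromines.

**Compound list**

1 | 4-(trimethylsilyl)but-3-yn-1-ol | C[Si](C)(C)C#CCCO | starting material
2 | tert-butyl tosylcarbamate | Cc1ccc(cc1)S(=O)(=O)NC(=O)OC(C)(C)C | starting material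
3 | tert-butyl tosyl[4-(trimethylsilyl)but-3-yn-1-yl]carbamate | Cc1ccc(cc1)S(=O)(=O)N(CCC#C[Si](C)(C)C)C(=O)OC(C)(C)C | intermediate
4 | 4-methyl-N-[4-(trimethylsilyl)but-3-yn-1-yl]benzenesulfonamide | Cc1ccc(cc1)S(=O)(=O)NCCC#C[Si](C)(C)C | intermediate
5 | phenyl[(trimethylsilyl)ethynyl]iodonium trifluoromethanesulfonate | C[Si](C)(C)C#C[I+]c1ccccc1.[O-]S(=O)(=O)C(F)(F)F | starting material
6 | potassium N-[4-(trimethylsilyl)but-3-yn-1-yl]tosylamide (not isolated) | [K+].Cc1ccc(cc1)S(=O)(=O)[N-]CCC#C[Si](C)(C)C | intermediate
7 | 4-methyl-N-[(trimethylsilyl)ethynyl]-N-[4-(trimethylsilyl)but-3-yn-1-yl]benzenesulfonamide | C[Si](C)(C)C#CN(CCC#C[Si](C)(C)C)S(=O)(=O)c1ccc(C)cc1 | intermediate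
8 | acetylene | C#C | starting material
9 | 1-tosyl-4,7-bis(trimethylsilyl)indoline | Cc1ccc(cc1)S(=O)(=O)N1CCc2c([Si](C)(C)C)ccc([Si](C)(C)C)c21 | intermediate
10 | 7-bromo-1-tosyl-4-(trimethylsilyl)indoline (not isolated) | Cc1ccc(cc1)S(=O)(=O)N1CCc2c([Si](C)(C)C)ccc(Br)c21 | intermediate
11 | 4,7-dibromo-1-tosylindoline | Cc1ccc(cc1)S(=O)(=O)N1CCc2c(Br)ccc(Br)c21 | intermediate
12 | 4,7-dibromo-1-tosyl-1H-indole | Cc1ccc(cc1)S(=O)(=O)n1ccc2c(Br)ccc(Br)c21 | intermediate
13 | 4,7-dibromo-2-lithio-1-tosyl-1H-indole (not isolated) | [Li]c1cc2c(Br)ccc(Br)c2n1S(=O)(=O)c1ccc(C)cc1 | intermediate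
14 | 4,7-dibromo-2-chloro-1-tosyl-1H-indole | Cc1ccc(cc1)S(=O)(=O)n1c(Cl)cc2c(Br)ccc(Br)c21 | intermediate
15 | 4,7-dibromo-2-chloro-1H-indole | Clc1cc2c(Br)ccc(Br)c2[nH]1 | intermediate
16 | 3,4,7-tribromo-2-chloro-1H-indole | Clc1[nH]c2c(Br)ccc(Br)c2c1Br | target

**Totals**

Total step count: 9. Longest linear sequence: 9 steps (from 1 or 2 to 16).

**Steps most likely to fail**

Step 4. Oxidative coupling of two silyl-capped alkynes at rhodium may be slow for steric reasons, so that acetylene oligomerisation and catalyst deactivation overtake the cross-cyclization and conversion stalls. The fallback sets out from diyne 7 and replaces catalysis by a stoichiometric titanium template. Ti(O-i-Pr)4/2 i-PrMgCl (Et2O, −78 to −50 °C) should couple the two silylalkynes, substrates well suited to low-valent titanium alkoxides, to the bicyclic titanacyclopentadiene F1. Ethynyl p-tolyl sulfone then inserts and expels sulfinate (metalative Reppe reaction) to give the aryltitanium F2 (titanium at C5 or C6, drawn at C5; both give the same arene). Aqueous acid protonates the C–Ti bond and the route is rejoined at 9.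

Step 5. Bromination of C5–H para to the sulfonamide nitrogen may compete with ipso attack at the less activated C4, and the HBr it releases would then cause protodesilylation, so the bromine pattern is lost. The fallback sets out from 9 and moves the halogenation through boron, which reacts only at C–Si. BBr3 (CH2Cl2, 0 °C to rt) should effect ipso-borodesilylation to 4,7-bis(dibromoboryl)-1-tosylindoline F3. Quenching with pinacol and Et3N gives 1-tosyl-4,7-bis(4,4,5,5-tetramethyl-1,3,2-dioxaborolan-2-yl)indoline F4. Copper-mediated bromodeboronation (CuBr2, MeOH/H2O, 80 °C) then places bromine only where boron stood, and the route is rejoined at 11.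

Step 6. Hydride abstraction by DDQ may be too slow, because the sulfonyl group ties up the nitrogen lone pair and two bromines deactivate the ring, giving incomplete conversion or decomposition on forcing. The fallback sets out from 11 and uses radical benzylic bromination (NBS, cat. AIBN, PhCF3, reflux) to give racemic 3,4,7-tribromo-1-tosylindoline F5, whose C3 stereocentre is destroyed in the next operation. DBU (THF, rt to 60 °C) then removes HBr by E2 elimination, driven by aromatisation, and the route is rejoined at 12.

**Further compounds**

F1 | step 4 | 2,2-diisopropoxy-titanacyclopentadiene fused to the N-tosyl pyrroline ring, both α-carbons bearing SiMe3 | CC(C)O[Ti]1(OC(C)C)C([Si](C)(C)C)=C2CCN(S(=O)(=O)c3ccc(C)cc3)C2=C1[Si](C)(C)C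
F2 | step 4 | [1-tosyl-4,7-bis(trimethylsilyl)indolin-5-yl]titanium diisopropoxide p-toluenesulfinate | Cc1ccc(cc1)S(=O)(=O)N1CCc2c([Si](C)(C)C)c([Ti](OC(C)C)(OC(C)C)OS(=O)c3ccc(C)cc3)cc([Si](C)(C)C)c21
F3 | step 5 | 4,7-bis(dibromoboryl)-1-tosylindoline | Cc1ccc(cc1)S(=O)(=O)N1CCc2c(B(Br)Br)ccc(B(Br)Br)c21
F4 | step 5 | 1-tosyl-4,7-bis(4,4,5,5-tetramethyl-1,3,2-dioxaborolan-2-yl)indoline | Cc1ccc(cc1)S(=O)(=O)N1CCc2c(B3OC(C)(C)C(C)(C)O3)ccc(B3OC(C)(C)C(C)(C)O3)c21
F5 | step 6 | 3,4,7-tribromo-1-tosylindoline (racemic) | Cc1ccc(cc1)S(=O)(=O)N1CC(Br)c2c(Br)ccc(Br)c21
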